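The earlier runs and the new flask were generated by integration for an exercise; scatter was added.

Slowness can be measured here without a clock, and that measure is what you carry from flask to flask.

| setting | east | south-east | west | flask |
|---|---|---|---|---|
| left-handed substrate | 0.10 M | 0.10 M | 0.10 M | 0.10 M |
| right-handed substrate | 0.10 M | 0.10 M | 0.10 M | 0.10 M |
| reagent | 0.10 M | 0.15 M | 0.20 M | 0.200 M |
| free catalyst | 7.6 mM | 7.6 mM | 11 mM | 7.6 mM |
| impurity | 1.3 mM | 1.3 mM | 1.3 mM | 1.3 mM |
| remark | run made earlier | run made earlier | run made earlier |  |
| time |  |  |  | 2.5 h |

| run | time / h | left-handed substrate / % | right-handed substrate / % |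
|---|---|---|---|
| east | 0.667 | 36 | 42 |
| east | 1.33 | 32 | 40 |
| east | 2.00 | 32 | 40 |
| east | 2.50 | 34 | 38 |
| south-east | 0.333 | 34 | 40 |
| south-east | 0.833 | 30 | 36 |
| south-east | 1.50 | 27 | 34 |
| south-east | 2.50 | 28 | 35 |
| west | 0.333 | 26 | 34 |
| west | 0.833 | 22 | 30 |
| west | 1.50 | 18 | 27 |
| west | 2.50 | 19 | 27 |

(each reading ± 1.5 percentage points)

- free catalyst is single-handed; left-handed substrate and right-handed substrate are mirror images of each other, charged as a racemate, each of them at the stated concentration
- on the list of suspects stand: reagent + free catalyst + left-handed substrate -> free catalyst + left-handed product; reagent + free catalyst + right-handed substrate -> free catalyst + right-handed product; free catalyst + impurity -> spent catalyst A; 2 reagent -> self-condensation product; free catalyst -> spent catalyst B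
- an excess is below zero if the other one leads

1. part of the left-handed substrate and right-handed substrate charged together that has reacted at 2.5 h
2. excess of left-handed product over right-handed product in the product at 2.5 h
3. excess of right-handed substrate over left-handed substrate among what is left of the two at 2.5 h

My reckoning builds the flask one process at a time.

1. Start with the main step, the two catalysed routes. Divide the fractional loss rate of the left-handed substrate by that of the right-handed substrate: reagent, free catalyst and time cancel, and a constant remains. This is the selectivity factor, the log of charged over left for the left-handed substrate divided by the same log for the right-handed substrate, and the last two west readings put it at 1.61, a reading with a scatter of 1.5 percentage points on each point.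

2. Add the impurity, 1.3 mM against 7.6 mM of free catalyst. Both routes run on the same free catalyst, so whatever it takes slows them together and the factor stays as it was.

3. Add catalyst decay and self-condensation. The south-east run, with the flask's catalyst charge, stops moving: its left-handed substrate reads 27% at 1.50 h and 28% at 2.50 h. I scale its log loss in proportion to reagent charge, from 0.15 M to 0.200 M, which gives 0.797 for this flask. That leaves 22.5% left-handed substrate, and the factor turns this into 30.5% right-handed substrate. My reckoning is therefore c 47.0%, eP 17.0% and eS 15.1%.

The forecast, from “a selectivity of about 1.65”, says c 46%, eP 18% and eS 15.3%, so its c is lower than mine.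

The flask gives c 44.5%, eP 18.1% and eS 14.5%.

    reagent + free catalyst + left-handed substrate → free catalyst + left-handed product (k = 0.510 L² mol⁻² s⁻¹)
    reagent + free catalyst + right-handed substrate → free catalyst + right-handed product (k = 0.310 L² mol⁻² s⁻¹)
    free catalyst + impurity → spent catalyst A (k = 13.0 L mol⁻¹ s⁻¹)
    2 reagent → self-condensation product (k = 7.60 × 10⁻⁴ L mol⁻¹ s⁻¹)
    free catalyst → spent catalyst B (k = 4.20 × 10⁻⁴ s⁻¹)

This flask keeps 47% of its charged left-handed substrate at 2.50 h, and the factor turns that into 62.6% of the right-handed substrate, against 64% found. The forecast's excesses rest on two things that a run can show otherwise: the factor, and how far the substrates have gone when the flask stops. The neighbouring flask with 0.50 M of reagent keeps 21% of its left-handed substrate, which the factor carries to 38.6% of the right-handed substrate, against 39% found, and to an eS of 28.4%, against 29.3% found.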